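**Retrosynthetic overview**
1. The target is reached by hydrogenolysis of four benzyl ethers, after fluoride has opened a di-tert-butylsilylene bridge. The protected dimer is cut at the flavanone C2–C1' bond into 5,7-bis(benzyloxy)chromone and an arylboronic acid; an enantioselective conjugate addition sets C2.
2. The boronic acid comes from an aryl chloride. Its biaryl bond (flavone C6 to ring B C3') is made by intramolecular palladium C–H arylation of a bis(aryloxy)silane built from 7,4'-di-O-benzylapigenin and 2-bromo-4-chlorophenol.
3. Feature the strategy rests on: the C6–C3' biaryl bond has an oxygen on each ortho carbon, flavone O5 on ring A and O4' on flavanone ring B (a 2,2'-biphenol). O5–H is hydrogen-bonded to the C4 carbonyl, so it is the one apigenin hydroxyl that carbonate benzylation spares, and it neighbours C6 but not C8. An O5–Si–O4' bridge can therefore deliver only the wanted bond.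
4. Ring order: the flavone rings come ready-made in apigenin; the seven-membered dioxasilepine closes in the biaryl-forming step; the chromone ring is built from 2',4',6'-trihydroxyacetophenone and becomes flavanone ring C in the conjugate addition; the silicon ring is opened just before debenzylation.

Key step: step 3

Assumption on the ligand: the (R) enantiomer of the tert-butyl pyridine-oxazoline ligand is taken to give the (2S) flavanone, by analogy with the facial sense this ligand class shows with cyclic enones. The hand is checked on a model addition before the boronic acid is committed, and the (S) ligand is used if the check points the other way.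
Assumption on the axis: the biaryl axis has no descriptor in the target and is treated as not configurationally fixed; any rotamer mixtures of the silicon-bridged intermediates are carried forward together.

**Route**

Step 1
Reactants: 1 apigenin
Product: 2 7,4'-di-O-benzylapigenin (7-benzyloxy-2-(4-benzyloxyphenyl)-5-hydroxychromen-4-one)
Conditions: BnBr (2.2 equiv), K2CO3, DMF, rt to 40 °C
Reagents that add atoms: benzyl bromide, BrCc1ccccc1
Why: Williamson etherification with a mild carbonate base alkylates the 7- and 4'-hydroxyls only, because the 5-hydroxyl is locked in a hydrogen bond to the C4 carbonyl and is far less acidic and nucleophilic.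

Step 2
Reactants: 2 7,4'-di-O-benzylapigenin; 3 2-bromo-4-chlorophenol
Product: 5 di-tert-butyl(2-bromo-4-chlorophenoxy)(flavon-5-yloxy)silane, the flavone being 7,4'-di-O-benzylapigenin bonded through O5, via flavone 5-O-silyl triflate 4 (not isolated)
Conditions: tBu2Si(OTf)2 (1.05 equiv), 2,6-lutidine, CH2Cl2, 0 °C to rt; then 3, imidazole, DMAP (cat.), rt to 40 °C
Reagents that add atoms: di-tert-butylsilyl bis(trifluoromethanesulfonate), CC(C)(C)[Si](OS(=O)(=O)C(F)(F)F)(OS(=O)(=O)C(F)(F)F)C(C)(C)C
Why: Stepwise silyl ether formation on a silyl bis(triflate): the very electrophilic ditriflate overcomes the low nucleophilicity of the hydrogen-bonded O5–H, the hindered monotriflate (covalent or closed onto the C4 carbonyl oxygen) does not take up a second flavone, and it is then opened by the unhindered, more acidic bromochlorophenol under imidazole/DMAP nucleophilic catalysis.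

Step 3
Reactants: 5 di-tert-butyl(2-bromo-4-chlorophenoxy)(flavon-5-yloxy)silane
Product: 6 silylene-bridged biaryl chloride: 7,4'-di-O-benzylapigenin carrying at C6 a 5-chloro-2-oxyphenyl group, with Si(t-Bu)2 bridging that oxygen and flavone O5 (dibenzo-1,3,2-dioxasilepine)
Conditions: Pd(OAc)2 (10 mol%), PPh3 (20 mol%), Cs2CO3, PivOH (30 mol%), degassed mesitylene (0.02 M), 120 °C
Reagents that add atoms: none
Why: Zerovalent palladium formed from Pd(OAc)2 and PPh3 inserts into the C–Br bond of 5, bromide is exchanged for pivalate, and the arylpalladium pivalate, held above the flavone by the O–Si–O bridge, cleaves C6–H by concerted metalation–deprotonation to an eight-membered diarylpalladacycle that reductively eliminates the C6–C3' bond. The closest known reaction type is the silicon-tethered intramolecular direct arylation of di-tert-butyl bis(aryloxy)silanes that leads to unsymmetrical 2,2'-biphenols, applied here to a flavone C–H partner. The one ring closed is the seven-membered 1,3,2-dioxasilepine (Si, two O, four aryl C), formed by aryl–aryl bond formation in the reductive elimination, and it is temporary. No stereocenter is created, and the new axis has no descriptor in the target. Site selectivity for C6 over C8 follows from the bridge, which is anchored on O5 and cannot span to C8, and from the acidity of C6–H between two oxygen-bearing carbons; ring closure is favoured over intermolecular coupling by the bridge and high dilution. Chemoselectivity for C–Br over C–Cl rests on the inertness of the electron-rich aryl chloride towards PPh3-ligated palladium at this temperature.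

Step 4
Reactants: 6 silylene-bridged biaryl chloride
Product: 7 silylene-bridged biaryl pinacol boronate (4,4,5,5-tetramethyl-1,3,2-dioxaborolan-2-yl in place of Cl)
Conditions: B2pin2, Pd2(dba)3 (2.5 mol%), XPhos (10 mol%), KOAc, 1,4-dioxane, 100 °C
Reagents that add atoms: bis(pinacolato)diboron, CC1(C)OB(OC1(C)C)B1OC(C)(C)C(C)(C)O1
Why: Miyaura borylation, in which the bulky electron-rich biarylphosphine lets zerovalent palladium insert into the electron-rich aryl chloride and acetate mediates transmetalation from the diboron, while the silylene, benzyl ethers and flavone are inert to KOAc in dry dioxane.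

Step 5
Reactants: 7 silylene-bridged biaryl pinacol boronate
Product: 8 silylene-bridged biaryl boronic acid (B(OH)2 para to the silylated ring B oxygen)
Conditions: NaIO4, NH4OAc, acetone/THF/H2O, rt
Reagents that add atoms: water, O
Why: Oxidative cleavage of a pinacol boronate: the small amount of pinacol released by reversible hydrolysis is destroyed irreversibly by periodate, which pulls the equilibrium to the boronic acid in a near-neutral buffer that the hindered bis(aryloxy)silane tolerates.

Step 6
Reactants: 9 2',4',6'-trihydroxyacetophenone
Product: 10 2'-hydroxy-4',6'-bis(benzyloxy)acetophenone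
Conditions: BnBr (2.1 equiv), K2CO3, acetone, reflux
Reagents that add atoms: benzyl bromide, BrCc1ccccc1
Why: Williamson etherification takes the 4'-hydroxyl and one of the two equivalent ortho hydroxyls, after which the last hydroxyl is firmly chelated to the acetyl carbonyl and resists alkylation under carbonate.

Step 7
Reactants: 10 2'-hydroxy-4',6'-bis(benzyloxy)acetophenone
Product: 11 (E)-1-[2,4-bis(benzyloxy)-6-hydroxyphenyl]-3-(dimethylamino)prop-2-en-1-one
Conditions: Me2NCH(OMe)2, toluene, 100 °C
Reagents that add atoms: N,N-dimethylformamide dimethyl acetal, COC(OC)N(C)C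
Why: Enaminone formation by condensation of the acetyl methyl group with the amide acetal, with loss of two methanol; the acetal carbon becomes the future chromone C2 and the chelated phenol stays free.

Step 8
Reactants: 11 (E)-enaminone
Product: 12 5,7-bis(benzyloxy)chromen-4-one
Conditions: conc. aq. HCl, CH2Cl2, 40 °C
Reagents that add atoms: none
Why: Acid-promoted addition–elimination chromone synthesis: the protonated enaminone acts as a vinylogous iminium ion, the phenol oxygen adds to its β-carbon in a six-membered closure, and loss of dimethylamine gives the pyranone, with the benzyl ethers untouched by brief exposure to aqueous acid.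

Step 9
Reactants: 8 silylene-bridged biaryl boronic acid; 12 5,7-bis(benzyloxy)chromen-4-one (2 equiv)
Product: 13 protected (2S)-flavanone–flavone: (2S)-5,7-bis(benzyloxy)flavanone whose ring B is the 2-oxyphenyl ring of the silylene-bridged biaryl (C3' bonded to flavone C6, O4' and flavone O5 bridged by Si(t-Bu)2, flavone part 7,4'-di-O-benzylated)
Conditions: Pd(OCOCF3)2 (10 mol%), (R)-4-tert-butyl-2-(2-pyridyl)-2-oxazoline (12 mol%), NH4PF6 (30 mol%), H2O (5 equiv), ClCH2CH2Cl, 60 °C
Reagents that add atoms: none
Why: Palladium-catalysed asymmetric conjugate addition of an arylboronic acid to a chromone (boron-to-palladium transmetalation on the cationic divalent palladium–pyridine-oxazoline complex, migratory insertion of the chromone C2=C3 bond into the aryl–palladium bond, protonation of the palladium enolate by water), in which the tert-butyl group of the (R)-ligand leaves one face of C2 open during insertion and so sets C2 as (S), while the boron-bearing carbon of 8 has two free ortho positions and the 2-aryl-substituted flavone double bond of 8 is too hindered to act as an acceptor.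

Step 10
Reactants: 13 protected (2S)-flavanone–flavone
Product: 14 tetrabenzyl ether with both biaryl-flanking phenols free: (2S)-5,7-bis(benzyloxy)-4'-hydroxyflavanone bearing at C3' the 6-yl group of 7,4'-di-O-benzylapigenin (free 5-OH)
Conditions: HF·pyridine, pyridine, THF, 0 °C to rt
Reagents that add atoms: none
Why: Fluoride-driven cleavage of both Si–O(aryl) bonds, favoured by the strength of the Si–F bond and run in a buffered acidic medium so that no phenoxide or enolate forms that could open the flavanone by retro-oxa-Michael reaction and erode C2; any rotamers of 13 converge on the same product.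

Step 11
Reactants: 14 tetrabenzyl ether
Product: 15 target CNP0277421.1: (2S)-naringenin joined through C3' to C6 of apigenin
Conditions: H2 (1 atm), Pd/C (10%), EtOAc/MeOH, rt, stopped at full conversion
Reagents that add atoms: none
Why: Catalytic hydrogenolysis of the four benzyl aryl ethers under neutral conditions, which is faster than reduction of the flavone C2=C3 bond or hydrogenolysis of the cyclic benzylic C2–O bond and leaves the C2 configuration untouched.

**Compound list**
1 | apigenin | O=c1cc(-c2ccc(O)cc2)oc2cc(O)cc(O)c12 | starting material
2 | 7,4'-di-O-benzylapigenin | O=c1cc(-c2ccc(OCc3ccccc3)cc2)oc2cc(OCc3ccccc3)cc(O)c12 | intermediate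
3 | 2-bromo-4-chlorophenol | Oc1ccc(Cl)cc1Br | starting material
4 | flavone 5-O-(di-tert-butyl)silyl triflate | CC(C)(C)[Si](OS(=O)(=O)C(F)(F)F)(Oc1cc(OCc2ccccc2)cc2oc(-c3ccc(OCc4ccccc4)cc3)cc(=O)c12)C(C)(C)C | intermediate
5 | di-tert-butyl(2-bromo-4-chlorophenoxy)(flavon-5-yloxy)silane | CC(C)(C)[Si](Oc1ccc(Cl)cc1Br)(Oc1cc(OCc2ccccc2)cc2oc(-c3ccc(OCc4ccccc4)cc3)cc(=O)c12)C(C)(C)C | intermediate
6 | silylene-bridged biaryl chloride (dibenzo-1,3,2-dioxasilepine) | CC(C)(C)[Si]1(C(C)(C)C)Oc2ccc(Cl)cc2-c2c(O1)c3c(=O)cc(-c4ccc(OCc5ccccc5)cc4)oc3cc2OCc2ccccc2 | intermediate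
7 | silylene-bridged biaryl pinacol boronate | CC(C)(C)[Si]1(C(C)(C)C)Oc2ccc(B3OC(C)(C)C(C)(C)O3)cc2-c2c(O1)c3c(=O)cc(-c4ccc(OCc5ccccc5)cc4)oc3cc2OCc2ccccc2 | intermediate
8 | silylene-bridged biaryl boronic acid | CC(C)(C)[Si]1(C(C)(C)C)Oc2ccc(B(O)O)cc2-c2c(O1)c3c(=O)cc(-c4ccc(OCc5ccccc5)cc4)oc3cc2OCc2ccccc2 | intermediate
9 | 2',4',6'-trihydroxyacetophenone | CC(=O)c1c(O)cc(O)cc1O | starting material
10 | 2'-hydroxy-4',6'-bis(benzyloxy)acetophenone | CC(=O)c1c(O)cc(OCc2ccccc2)cc1OCc1ccccc1 | intermediate
11 | (E)-1-[2,4-bis(benzyloxy)-6-hydroxyphenyl]-3-(dimethylamino)prop-2-en-1-one | CN(C)/C=C/C(=O)c1c(O)cc(OCc2ccccc2)cc1OCc1ccccc1 | intermediate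
12 | 5,7-bis(benzyloxy)chromen-4-one | O=c1ccoc2cc(OCc3ccccc3)cc(OCc3ccccc3)c12 | intermediate
13 | protected (2S)-flavanone–flavone with silylene bridge | O=C1C[C@@H](c2ccc3c(c2)-c2c(O[Si](C(C)(C)C)(C(C)(C)C)O3)c3c(=O)cc(-c4ccc(OCc5ccccc5)cc4)oc3cc2OCc2ccccc2)Oc2cc(OCc3ccccc3)cc(OCc3ccccc3)c21 | intermediate
14 | tetrabenzyl ether with both biaryl-flanking phenols free | O=C1C[C@@H](c2ccc(O)c(-c3c(O)c4c(=O)cc(-c5ccc(OCc6ccccc6)cc5)oc4cc3OCc3ccccc3)c2)Oc2cc(OCc3ccccc3)cc(OCc3ccccc3)c21 | intermediate
15 | CNP0277421.1 | O=C1C[C@@H](c2ccc(O)c(-c3c(O)cc4oc(-c5ccc(O)cc5)cc(=O)c4c3O)c2)Oc2cc(O)cc(O)c21 | target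

**Totals**
Total step count: 11.
Longest linear sequence: 8 steps (steps 1, 2, 3, 4, 5, 9, 10, 11 from apigenin); the chromone branch (steps 6, 7, 8) joins at step 9.

**Steps most likely to fail**

Step 3. The arylpalladium intermediate may be reduced (hydrodebromination), or the Si–O bonds may be cleaved by carbonate and pivalate at 120 °C, faster than metalation of the crowded C6–H, so the bridge is lost before the bond forms. The fallback replaces C–H activation by a cross-coupling of two prefunctionalised partners and sets out from 2. Iodination ortho to the free 5-hydroxyl (benzyltrimethylammonium dichloroiodate, CaCO3, CH2Cl2/MeOH, rt) is expected to go to C6 and give 6-iodo-7,4'-di-O-benzylapigenin F1. Suzuki–Miyaura coupling of F1 with commercial (5-chloro-2-hydroxyphenyl)boronic acid (PdCl2(dppf), aqueous K2CO3, DME, 85 °C; the C–I bond reacts and the C–Cl bond stays) should give the biaryl diol 7-benzyloxy-2-(4-benzyloxyphenyl)-6-(5-chloro-2-hydroxyphenyl)-5-hydroxychromen-4-one F2. Bridging its two biaryl-flanking hydroxyls with tBu2Si(OTf)2 and 2,6-lutidine in CH2Cl2 closes the same dioxasilepine and rejoins the route at 6.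

Step 9. Insertion into the electron-rich 5,7-dialkoxychromone may be slow, so that protodeboronation of the boronic acid and slow loss of the silicon bridge to fluoride released from hexafluorophosphate compete; facial selectivity may also be lower than with simple boronic acids. The fallback changes metal and mechanism and sets out from 8 and 12. It uses a monovalent rhodium hydroxide carrying a chiral diene, generated from [RhCl(C2H4)2]2, a C2-symmetric chiral bicyclo[2.2.2]octadiene and a substoichiometric amount of aqueous KOH in dioxane/water at 40 °C. Asymmetric 1,4-addition by aryl transfer from boron to rhodium, insertion and hydrolysis of the rhodium enolate should give 13, where the route is rejoined. For either catalyst the hand is fixed beforehand on a model. 4-Benzyloxyphenylboronic acid and 12 should give (2S)-5,7,4'-tri-O-benzylnaringenin F3. Its configuration is read from electronic circular dichroism (a (2S)-flavanone shows a positive band near 330 nm and a negative band near 290 nm). After hydrogenolysis (H2, Pd/C) to (2S)-naringenin F4, it is confirmed by chiral HPLC against the commercial natural enantiomer.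

Step 2. Silylation of the hydrogen-bonded, peri-hindered O5–H may stay incomplete, or the two aryloxy groups may scramble to symmetrical bis(aryloxy)silanes during the second substitution. The fallback reverses the order of assembly and uses a preformed phenoxide; it sets out from 3 and 2. Phenol 3 with tBu2Si(OTf)2 and 2,6-lutidine in CH2Cl2 at 0 °C should give (2-bromo-4-chlorophenoxy)di-tert-butylsilyl triflate F5. Separately, 2 is deprotonated with NaH in THF to its sodium 5-phenoxide F6, in which the hydrogen bond is broken. Addition of F6 to F5 displaces triflate and rejoins the route at 5.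

**Further compounds**
F1 | step 3 | 6-iodo-7,4'-di-O-benzylapigenin | O=c1cc(-c2ccc(OCc3ccccc3)cc2)oc2cc(OCc3ccccc3)c(I)c(O)c12
F2 | step 3 | 7-benzyloxy-2-(4-benzyloxyphenyl)-6-(5-chloro-2-hydroxyphenyl)-5-hydroxychromen-4-one | O=c1cc(-c2ccc(OCc3ccccc3)cc2)oc2cc(OCc3ccccc3)c(-c3cc(Cl)ccc3O)c(O)c12
F3 | step 9 | (2S)-5,7,4'-tri-O-benzylnaringenin | O=C1C[C@@H](c2ccc(OCc3ccccc3)cc2)Oc2cc(OCc3ccccc3)cc(OCc3ccccc3)c21
F4 | step 9 | (2S)-naringenin | O=C1C[C@@H](c2ccc(O)cc2)Oc2cc(O)cc(O)c21
F5 | step 2 | (2-bromo-4-chlorophenoxy)di-tert-butylsilyl triflate | CC(C)(C)[Si](OS(=O)(=O)C(F)(F)F)(Oc1ccc(Cl)cc1Br)C(C)(C)C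
F6 | step 2 | sodium 5-phenoxide of 7,4'-di-O-benzylapigenin | [Na+].[O-]c1cc(OCc2ccccc2)cc2oc(-c3ccc(OCc4ccccc4)cc3)cc(=O)c12
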